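Read the substrate first.

| flask | substrate | partner | initiator | temperature | remark | time |
|---|---|---|---|---|---|---|
| north-west | 1.5 M | 1.8 M | 52 mM | 5 °C | the very flask that is asked about, followed so far |  |
| flask | 1.5 M | 1.80 M | 52 mM | 5 °C |  | 2.0 d |

- north-west (time / h: target / %, substrate / %): 3.00: 10.7, 67.9; 6.00: 14.4, 46.6; 10.0: 17.1, 30.5; 20.0: 20.0, 14.6; 40.0: 21.4, 9.5

(scatter of a reading: 0.5 percentage points)

- additions bring no volume worth counting
- the earlier runs do not show what temperature does; that part of a forecast is a guess

- grey: change nothing and wait 25 h more
- ochre: at 2.0 d take out 90% of the by-product then present, then wait 25 h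
- violet: at 2.0 d raise the temperature by 20 K, then wait 25 h

1. target, in percent of the substrate first charged, at 2.0 d
2. what to do for the largest gain in target; "none" if nothing gains more than 2 percentage points (grey / ochre / violet / none)
3. target present, in percent of the substrate first charged, after ochre
4. target present, in percent of the substrate first charged, after violet

What do these runs let you carry forward? I would carry the marginal yield, the points of target gained per point of substrate lost, an incremental selectivity, read between 3.00 h and 20.0 h as 0.174.

Why start at 3.00 h and not at the charge? Because the first reading stands at 0.333 of target per point of substrate consumed, higher than that slope, and the readings from there to 20.0 h lie along one slope, I take, as a working assumption, whatever is quick as settled by that first reading and count increments from there.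

Then what stands at 2.0 d? I take the 40.0 h substrate of 9.5% as the level there, a bet on the stall, and going from the 20.0 h reading I get 20.9% of target, which is 0.51 percentage points under the 40.0 h reading, against a scatter of 0.5 points.

And waiting? Even if that whole remainder of substrate went on at this yield, it would bring 1.7 points, less than the 2 points that counts, so grey is useless on this reckoning.

Where is the weak spot? The slope counts target made from substrate and says nothing of target that might come from elsewhere, and the earlier runs do not show temperature at all, so on violet and ochre I hold no number of my own.

The forecast gives 21.6% at 2.0 d, above my figure, then 23.1% after ochre and 22% after violet, which it calls “a small gain from restarted conversion”, and its choice is none.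

The flask gives 20.7% at 2.0 d, 20.7% after ochre and 30.3% after violet, so the choice is violet, with gains of 0.055 points for grey, 0.055 points for ochre and 9.6 points for violet.

    initiator → 2 initiating radical (k = 3.80 × 10⁻⁵ s⁻¹, Ea = 90.0 kJ mol⁻¹)
    substrate + initiating radical → capped initiator + first chain carrier (k = 3300 M⁻¹ s⁻¹, Ea = 31.0 kJ mol⁻¹)
    partner + first chain carrier → target + second chain carrier (k = 220 M⁻¹ s⁻¹, Ea = 39.0 kJ mol⁻¹)
    substrate + second chain carrier → by-product + first chain carrier (k = 26.0 M⁻¹ s⁻¹, Ea = 47.0 kJ mol⁻¹)
    first chain carrier → ended carrier (k = 20.0 s⁻¹, Ea = 53.0 kJ mol⁻¹)
    2 second chain carrier → ended chains (k = 5.00 × 10⁶ M⁻¹ s⁻¹, Ea = 13.0 kJ mol⁻¹)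
    target ⇌ isomer of the product (K = 0.590, k = 5.20 × 10⁻⁵ s⁻¹, Ea = 99.0 kJ mol⁻¹, ΔH = −66.0 kJ mol⁻¹)
    substrate ⇌ dormant form (K = 5.80, k = 2.20 × 10⁻⁵ s⁻¹, Ea = 90.0 kJ mol⁻¹, ΔH = −10.0 kJ mol⁻¹)
    (constants at 5 °C)

In this flask the marginal yield on the 9.62% of substrate left at 48.0 h comes to 1.7 points, and violet gains more than that, while 12.2% of isomer of the product stands beside the target, a pair relaxing with a half-life by that step alone of 1.37 h, short against 2.0 d. The same flask read at 12.0 h holds 26.1% of substrate, so the slope carried on from the 10.0 h reading gives 17.9% of target, and that flask holds 17.9%, with 9.38% of isomer of the product beside it.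

(Readings and results were computed from invented constants; noise was put on by code.)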